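## Structural features

The target is (2R,3S,4S,5R)-2,5-bis(4-hydroxy-3-methoxyphenyl)-3,4-dimethyloxolan-3-ol: one oxolane ring (O1, C2–C5) with two identical 4-hydroxy-3-methoxyphenyl groups on C2 and C5, a methyl and a hydroxyl on C3, and a methyl on C4. All four ring carbons are stereocentres and stand in a row (C2–C3–C4–C5), and C3 is a fully substituted tertiary carbinol between two of them. The two aryl groups are cis, the C3 methyl lies on their face, and the C3 hydroxyl and the C4 methyl lie together on the other face. The ring C–O bonds are both benzylic and para to a phenolic oxygen, so acid can ionise them (epimerisation at C2 or C5) and hydrogenolysis can cleave them. The tertiary alcohol can be lost by dehydration, and the free phenols are easily oxidised. The real difficulty is the relative configuration of four contiguous centres, one of them the tertiary carbinol, together with the absolute configuration of a molecule that departs from mirror symmetry only at C3 and C4. The key step uses this near symmetry: O1 with its two identical aryl carbinol carbons C2 and C5 is the C–O–C unit of a symmetrical diaryl carbonyl ylide, and C3–C4 is a trisubstituted alkene, so C2–C3 and C4–C5 can be formed in one cycloaddition.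

## Logic of the disconnections

16 to 15: the two phenolic O–CH2 bonds are cut. The phenols would interfere with photo-oxidation, hydride reagents and sulfonylation, so they stay masked to the end. The benzyl ether is chosen because the aldehyde that carries it, 1, is commercial and no protection step is needed. The demand on the forward step is that unmasking spares the benzylic C–O bonds of the ring.

15 to 12 (through 14 and 13): a C–H bond of the C3 methyl is traced back to a C–O bond. That carbon has to enter as a carbonyl carbon, because only then does it activate the alkene partner of the cycloaddition. The gain is that 12 is the fully reduced form of an α-oxygenated acyl derivative. The demand is deoxygenation of the primary position without breaking the tertiary C3–O bond, which is met by closing the oxirane 14 and opening it with hydride.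

12 to 11: the acyl C–N bond to the auxiliary and the O–acetyl bond are restored. The imide carbonyl activates and orients the alkene, the auxiliary carries the absolute information, and the acetate holds the enol oxygen in place. The gain is that 11 is the direct cycloadduct. The demand is that hydride attacks the exocyclic carbonyl of a hindered imide.

11 to 3 and 9 (through 10): C2–C3 and C4–C5 are cut. These bonds flank O1 symmetrically, so C2–O1–C5 becomes the symmetrical ylide 10, available from 3, and C3–C4 becomes the alkene of 9. The gain is the largest in the route: the ring and all four stereocentres arise in one step from two achiral or racemic-tolerant pieces. The demands are a W-shaped ylide, transfer of the (Z) geometry, endo orientation of the imide carbonyl, and addition to one alkene face.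

9 to 6 and 7, then 6 to 4: the N–acyl bond is cut, then the enol O–acetyl bond. This leads to the commercial compounds 7 and 4. The demands are a (Z)-selective enol acetylation and an N-acylation mild enough to leave the enol ester alone.

3 to 2, then 2 to 1: the two C–O bonds of the oxirane are cut (oxygen transfer to an alkene), then the C=C bond. Both halves are the same commercial aldehyde 1, two molecules of which are joined. The C–C bond made in the coupling is the one later broken in forming 10; it only holds the two aryl carbinol carbons together until oxygen bridges them. The demand is an acid-free epoxidation, because 3 is very sensitive to acid.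

## Other disconnections considered

Alternative 1: The cut runs through O1–C2 and C2–C3. C2 with its aryl group becomes a carbene carbon, and the other four ring atoms come from the anti-aldol A2 (its hydroxyl oxygen is O1, its ketone carbon is C3). In the forward sense Rh2(OAc)4 would decompose the aryl diazoacetate A3, the hydroxyl of A2 would add to the rhodium carbene, and the oxonium ylide would close onto the ketone in an intramolecular aldol step to give A1.
- In its favour: the tertiary carbinol C3 with its methyl group arises directly, which is better than the chosen plan, where that methyl must be carved out of a carbonyl group. The C4/C5 pair can come from a catalytic asymmetric aldol reaction, so no stoichiometric auxiliary is needed. No photochemistry is involved.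
- Against it here: A1 carries an ester on C2, a quaternary benzylic ether carbon. Its replacement by hydrogen on a defined face (saponification, Barton decarboxylation, hydrogen-atom capture by an α-oxy benzylic radical) would set C2 in a step of uncertain selectivity. Simple O–H insertion by proton shift would compete with the aldol trapping. A2 is prone to retro-aldol cleavage and dehydration.
- Comparison: on structure, it uses the unsymmetrical C3/C4 part well but ignores the equivalence of C2 and C5. On mechanism, both key steps pass through ylides and make two bonds; control is from the substrate there and from an auxiliary here, and neither is secure. On step economy it would be longer (about ten or eleven steps against eight) because the ester has to be excised. It is the equal of the chosen plan in convergence.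

Alternative 2: The cut is O1–C5 alone, leading back to the open-chain diol A5 with one free phenol. In the forward sense Ag2O would oxidise the 4-alkyl-2-methoxyphenol of A5 to its p-quinone methide, and the C2 hydroxyl would add to the methide carbon in a five-membered conjugate closure to give A4, one debenzylation from the target.
- In its favour: the closure is ionic, mild and reversible. Only one stereocentre (C5) is formed, and the preference of the aryl group to lie trans to the C4 methyl is what the target requires. On predictability of stereochemistry this is the better of the two plans. The other three centres can be set by reliable open-chain methods with catalytic absolute control. Only one step follows the key step, against three in the chosen plan.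
- Against it here: the two aryl rings must be differentiated (one free phenol, one ether), so the symmetry is not used and two building blocks are needed. The oxidation can divert into phenoxyl coupling or into tautomerisation of the methide to a styrene through the C4 hydrogen. Making A5 with three contiguous centres is a linear task of roughly nine to eleven steps.
- Comparison: on structure the chosen plan is the better, since it exploits the identical halves. On mechanism the alternative is the safer. On step economy the chosen plan is shorter and more convergent.

Alternative 3: The cut runs through C4–C5 and O1–C2. In the forward sense BF3·OEt2 would activate aldehyde A8 (the same compound as 1) towards anti-SE2′ attack by the (Z)-allylsilane A7. The β-silyl cation would undergo a 1,2-silyl shift, and the oxygen would close onto the benzylic carbon to give A6, in which silicon stands for the C3 hydroxyl. A Tamao–Fleming oxidation (retention) and debenzylation would follow.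
- In its favour: it is convergent and uses the same commercial aldehyde. All four centres derive from one stereogenic C–Si centre through a stereospecific cascade, a better-defined source of absolute configuration than a remote auxiliary. The tertiary carbinol is reached without degrading a carbonyl group, in two steps after the key step against three here.
- Against it here: the shift must create a fully substituted silicon-bearing C3. The cation at C2 is a long-lived 4-alkoxybenzyl cation, so closure may lose stereochemical fidelity and loss of silicon (simple allylation) may compete, the more so with the small PhMe2Si group that the oxidation needs. The electrophile required to cleave the phenyl–silicon bond (HBF4, bromine sources, Hg(OAc)2) threatens the electron-rich rings and the benzylic ethers. Enantiopure A7 is itself a synthesis of several steps.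
- Comparison: on structure it uses only one of the two equivalent aryl carbinol carbons as such. On mechanism the chosen concerted cycloaddition should transfer geometry more faithfully than a stepwise cationic cascade, while the alternative is the better on the origin of absolute configuration. On step economy the two plans are about equal.

Key step: step 5

Assumption (stereochemical model): in the unchelated, dipole-opposed s-trans rotamer of 9 the benzyl group of the auxiliary lies on one side of the alkene; 7 is defined as the enantiomer that gives the required Cα-si addition.

## Route

Step 1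
Reactants: 1 4-benzyloxy-3-methoxybenzaldehyde (first molecule); 1 4-benzyloxy-3-methoxybenzaldehyde (second molecule; 2 equiv of 1 in all)
Product: 2 (E)-1,2-bis(4-benzyloxy-3-methoxyphenyl)ethene
Conditions: TiCl4, Zn, THF, 0 °C then reflux
Reagents that add atoms: none
Why: McMurry reductive coupling on low-valent titanium joins two molecules of 1 head to head through a titanium pinacolate that is deoxygenated at reflux, so both aldehyde oxygens are lost to titanium; aryl aldehydes should give mainly the crystalline (E)-stilbene, and aryl benzyl and methyl ethers are inert. The alkene geometry does not matter later, because both oxirane isomers lead to the same ylide.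

Step 2
Reactants: 2 (E)-1,2-bis(4-benzyloxy-3-methoxyphenyl)ethene
Product: 3 trans-2,3-bis(4-benzyloxy-3-methoxyphenyl)oxirane (racemic)
Conditions: KHSO5 (as 2KHSO5·KHSO4·K2SO4), acetone, NaHCO3, Bu4NHSO4 (cat.), CH2Cl2/H2O, 0 °C to rt
Reagents that add atoms: potassium peroxymonosulfate, [K+].[O-]S(=O)(=O)OO (its oxygen atom is passed on through dimethyldioxirane, CC1(C)OO1, formed from acetone in the flask)
Why: Dioxirane epoxidation is concerted and stereospecific (trans oxirane from the (E)-alkene) and leaves only acetone; this replaces a peracid because bis(4-alkoxyphenyl)oxiranes are opened or rearranged by the carboxylic acid a peracid would release. The product should be purified on base-washed silica and used soon.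

Step 3
Reactants: 4 2-oxobutanoic acid
Product: 6 (Z)-2-acetoxybut-2-enoic acid, via mixed acetic anhydride 5 (not isolated)
Conditions: Ac2O, TsOH·H2O (cat.), 80 °C; then H2O, THF, rt
Reagents that add atoms: acetic anhydride, CC(=O)OC(C)=O
Why: Acid-catalysed enol acetylation of an α-keto acid, the reaction type by which arylpyruvic acids give α-acetoxycinnamic acids; the equilibrating conditions should favour the (Z) isomer with the methyl group away from the carboxyl group. Mild hydrolysis should cleave only the far more reactive carboxylic anhydride of 5.

Step 4
Reactants: 6 (Z)-2-acetoxybut-2-enoic acid; 7 4-benzyloxazolidin-2-one (the enantiomer leading to 16)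
Product: 9 4-benzyl-3-[(Z)-2-acetoxybut-2-enoyl]oxazolidin-2-one, via mixed pivalic anhydride 8 (not isolated)
Conditions: PivCl, Et3N, THF, −20 °C; then 7, LiCl, −20 °C to rt
Reagents that add atoms: none
Why: N-Acylation of an oxazolidinone through a mixed pivalic anhydride in the presence of LiCl is the standard mild route to enoyl imides; the hindered pivaloyl carbonyl directs attack to the enoyl carbonyl. No strong base meets the enol acetate, and the alkene geometry is not at risk.

Step 5
Reactants: 3 trans-2,3-bis(4-benzyloxy-3-methoxyphenyl)oxirane (racemic); 9 4-benzyl-3-[(Z)-2-acetoxybut-2-enoyl]oxazolidin-2-one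
Product: 11 3-{[(2R,3S,4S,5R)-3-acetoxy-2,5-bis(4-benzyloxy-3-methoxyphenyl)-4-methyloxolan-3-yl]carbonyl}-4-benzyloxazolidin-2-one, via carbonyl ylide 10 (not isolated)
Conditions: 2,4,6-triphenylpyrylium tetrafluoroborate (5 mol%), 9 (1.5 equiv), 4 Å molecular sieves, CH2Cl2, argon, blue LEDs (ca. 420–450 nm), rt
Reagents that add atoms: none
Why: The excited pyrylium salt oxidises 3 by one electron, the oxirane radical cation opens at its C–C bond, and back electron transfer from the pyranyl radical gives carbonyl ylide 10, which should relax to the W-shaped form with both aryl groups outside whatever the geometry of 3. The closest known reaction type is the sensitised electron-transfer (3+2) cycloaddition of 2,3-diaryloxiranes with electron-poor alkenes to give cis-2,5-diaryloxolanes; the donor-substituted, nucleophilic ylide is matched with the acceptor-activated alkene of 9. The oxolane is closed by a concerted suprafacial–suprafacial 1,3-dipolar cycloaddition in which C2–C3 and C4–C5 form together, so no separate exo or endo ring-closing event is involved. C2 and C5 (aryl groups cis) are set by the W geometry of the ylide, and the cis relation of the C3 oxygen and the C4 methyl is set by the (Z) geometry of 9, which a concerted addition transfers. The relation of C3 and C4 to C2 and C5 is set by the endo orientation of the imide carbonyl, which should be favoured by attraction between the carbonyl oxygen and the positively polarised ylide oxygen and by the β-methyl group, which in the exo mode would sit under the dipole and cis to an aryl group. The absolute configuration is set by the auxiliary: in the endo arrangement the oxazolidinone lies beneath an aryl group of the dipole, and in the rotamer of the assumption its benzyl group covers one face, so with the appropriate enantiomer the ylide should add to the Cα-si face. The step needs trapping of the ylide to outrun reclosure, rearrangement and oxygenation, which excess 9, exclusion of acid and oxygen and a low sensitiser loading should secure; any minor facial or exo isomer is a diastereomer of 11 and can be removed at this stage by chromatography or crystallisation.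

Step 6
Reactants: 11 3-{[(2R,3S,4S,5R)-3-acetoxy-2,5-bis(4-benzyloxy-3-methoxyphenyl)-4-methyloxolan-3-yl]carbonyl}-4-benzyloxazolidin-2-one
Product: 12 (2R,3R,4S,5R)-2,5-bis(4-benzyloxy-3-methoxyphenyl)-3-(hydroxymethyl)-4-methyloxolan-3-ol
Conditions: LiAlH4, THF, 0 °C; aq. potassium sodium tartrate
Reagents that add atoms: none
Why: Hydride reduction of the N-acyloxazolidinone at its exocyclic carbonyl (reductive removal of the auxiliary, which is recovered) and of the tertiary acetate should give the primary–tertiary 1,2-diol. No bond to a stereocentre is broken; the descriptor of C3 changes only through the priority rules.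

Step 7
Reactants: 12 (2R,3R,4S,5R)-2,5-bis(4-benzyloxy-3-methoxyphenyl)-3-(hydroxymethyl)-4-methyloxolan-3-ol
Product: 15 (2R,3S,4S,5R)-2,5-bis(4-benzyloxy-3-methoxyphenyl)-3,4-dimethyloxolan-3-ol, via primary tosylate 13 (not isolated), via spiro-epoxide 14 (not isolated)
Conditions: NaH, N-tosylimidazole, THF, 0 °C to rt; then LiEt3BH, 0 °C to rt; H2O
Reagents that add atoms: none
Why: The less hindered primary alkoxide is sulfonylated by N-tosylimidazole and the neighbouring tertiary alkoxide displaces the tosylate (3-exo-tet) to give oxirane 14, the known one-flask conversion of 1,2-diols into epoxides. LiEt3BH should then open 14 by SN2 delivery of hydride to the unsubstituted carbon, the standard reduction of 2,2-disubstituted oxiranes to tertiary methyl carbinols; the C3–O bond is never broken, so the carbinol configuration is retained.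

Step 8
Reactants: 15 (2R,3S,4S,5R)-2,5-bis(4-benzyloxy-3-methoxyphenyl)-3,4-dimethyloxolan-3-ol
Product: 16 (2R,3S,4S,5R)-2,5-bis(4-hydroxy-3-methoxyphenyl)-3,4-dimethyloxolan-3-ol
Conditions: H2 (1 atm), 10% Pd/C, EtOAc, rt
Reagents that add atoms: none
Why: Catalytic hydrogenolysis of the two aryl benzyl ethers; under neutral conditions at atmospheric pressure the O–benzyl bonds should be cleaved much faster than the benzylic C–O bonds of the oxolane. The reaction is stopped after uptake of two equivalents of hydrogen, and no stereocentre is touched.

## Compound list

1 | 4-benzyloxy-3-methoxybenzaldehyde | COc1cc(C=O)ccc1OCc1ccccc1 | starting material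
2 | (E)-1,2-bis(4-benzyloxy-3-methoxyphenyl)ethene | COc1cc(/C=C/c2ccc(OCc3ccccc3)c(OC)c2)ccc1OCc1ccccc1 | intermediate
3 | trans-2,3-bis(4-benzyloxy-3-methoxyphenyl)oxirane, racemic (one enantiomer drawn) | COc1cc([C@@H]2O[C@H]2c3ccc(OCc4ccccc4)c(OC)c3)ccc1OCc1ccccc1 | intermediate
4 | 2-oxobutanoic acid | CCC(=O)C(=O)O | starting material
5 | acetic (Z)-2-acetoxybut-2-enoic anhydride | C/C=C(\OC(C)=O)C(=O)OC(C)=O | intermediate
6 | (Z)-2-acetoxybut-2-enoic acid | C/C=C(\OC(C)=O)C(=O)O | intermediate
7 | 4-benzyloxazolidin-2-one, enantiopure (its stereocentre left unspecified in all SMILES) | O=C1NC(Cc2ccccc2)CO1 | starting material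
8 | (Z)-2-acetoxybut-2-enoic pivalic anhydride | C/C=C(\OC(C)=O)C(=O)OC(=O)C(C)(C)C | intermediate
9 | 4-benzyl-3-[(Z)-2-acetoxybut-2-enoyl]oxazolidin-2-one | C/C=C(\OC(C)=O)C(=O)N1C(Cc2ccccc2)COC1=O | intermediate
10 | bis(4-benzyloxy-3-methoxyphenyl) carbonyl ylide, W-shaped form (one resonance structure drawn) | COc1cc(/C=[O+]/[CH-]c2ccc(OCc3ccccc3)c(OC)c2)ccc1OCc1ccccc1 | intermediate
11 | 3-{[(2R,3S,4S,5R)-3-acetoxy-2,5-bis(4-benzyloxy-3-methoxyphenyl)-4-methyloxolan-3-yl]carbonyl}-4-benzyloxazolidin-2-one | COc1cc([C@H]2O[C@@H](c3ccc(OCc4ccccc4)c(OC)c3)[C@H](C)[C@]2(C(=O)N5C(Cc6ccccc6)COC5=O)OC(C)=O)ccc1OCc1ccccc1 | intermediate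
12 | (2R,3R,4S,5R)-2,5-bis(4-benzyloxy-3-methoxyphenyl)-3-(hydroxymethyl)-4-methyloxolan-3-ol | COc1cc([C@H]2O[C@@H](c3ccc(OCc4ccccc4)c(OC)c3)[C@H](C)[C@]2(CO)O)ccc1OCc1ccccc1 | intermediate
13 | [(2R,3R,4S,5R)-2,5-bis(4-benzyloxy-3-methoxyphenyl)-3-hydroxy-4-methyloxolan-3-yl]methyl 4-methylbenzenesulfonate | COc1cc([C@H]2O[C@@H](c3ccc(OCc4ccccc4)c(OC)c3)[C@H](C)[C@]2(COS(=O)(=O)c5ccc(C)cc5)O)ccc1OCc1ccccc1 | intermediate
14 | (3R,4R,6R,7S)-4,6-bis(4-benzyloxy-3-methoxyphenyl)-7-methyl-1,5-dioxaspiro[2.4]heptane | COc1cc([C@H]2O[C@@H](c3ccc(OCc4ccccc4)c(OC)c3)[C@H](C)[C@@]25CO5)ccc1OCc1ccccc1 | intermediate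
15 | (2R,3S,4S,5R)-2,5-bis(4-benzyloxy-3-methoxyphenyl)-3,4-dimethyloxolan-3-ol | COc1cc([C@H]2O[C@@H](c3ccc(OCc4ccccc4)c(OC)c3)[C@H](C)[C@]2(C)O)ccc1OCc1ccccc1 | intermediate
16 | (2R,3S,4S,5R)-2,5-bis(4-hydroxy-3-methoxyphenyl)-3,4-dimethyloxolan-3-ol | COc1cc([C@H]2O[C@@H](c3ccc(O)c(OC)c3)[C@H](C)[C@]2(C)O)ccc1O | target

## Step count and least certain steps

Total: 8 steps. Longest linear sequence: 6 steps (steps 1, 2, 5, 6, 7, 8; the branch through steps 3 and 4 is equally long).

Step 5 (key step). What may go wrong:
- slow capture of the ylide by a trisubstituted alkene, so that reclosure, rearrangement to carbonyl compounds or oxygenation of the ylide takes over;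
- insufficient endo preference;
- weak facial discrimination, because the imide cannot be locked by chelation under these conditions and its rotamers may expose both faces;
- further photo-oxidation of the electron-rich product by the sensitiser.

Fallback, setting out from 3 and returning at 12: the acyclic imide is replaced by a rigid, flat, s-cis-locked captodative dipolarophile whose face control does not depend on rotamers. Commercial (R)-2-hydroxybutanoic acid and pivalaldehyde are condensed (TsOH cat., pentane, azeotropic removal of water) to (2R,5R)-2-tert-butyl-5-ethyl-1,3-dioxolan-4-one F1, whose cis isomer is purified. Radical bromination (NBS, AIBN) gives 5-bromo-2-tert-butyl-5-ethyl-1,3-dioxolan-4-one F2, and elimination with Et3N gives (2R,5Z)-2-tert-butyl-5-ethylidene-1,3-dioxolan-4-one F3. Under the conditions of step 5 the ylide from 3 should add to the face of F3 opposite the tert-butyl group (the Cα-si face) with the small lactone carbonyl endo, to give (2R,5S,6R,8R,9S)-2-tert-butyl-6,8-bis(4-benzyloxy-3-methoxyphenyl)-9-methyl-1,3,7-trioxaspiro[4.4]nonan-4-one F4. LiAlH4 then reduces the lactone and releases the acetal to give 12 directly.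

Step 6. What may go wrong: hydride attack at the endocyclic carbonyl of the hindered imide (ring opening of the auxiliary followed by reduction of the resulting amide to an amine), or acyl transfer to the freed tertiary alkoxide before the imide is reduced. Fallback, from 11 back to 12: hydrolysis with LiOH/H2O2 in THF/H2O, where hydroperoxide attacks the exocyclic carbonyl selectively and the acetate is also removed, gives (2R,3S,4S,5R)-2,5-bis(4-benzyloxy-3-methoxyphenyl)-3-hydroxy-4-methyloxolane-3-carboxylic acid F5, which is reduced to 12 with LiAlH4 or BH3·THF.

Step 3. What may go wrong: self-condensation or decarboxylation of the keto acid in hot acidic anhydride, incomplete (Z) selectivity, or loss of the enol acetate during hydrolysis of 5. Fallback, from 4 and 7 back to 9: 4 is converted with Cl2CHOCH3 into 2-oxobutanoyl chloride F6, which acylates lithiated 7 (n-BuLi, THF, −78 °C) to give 4-benzyl-3-(2-oxobutanoyl)oxazolidin-2-one F7. Enol acetylation of the more acidic keto imide (Ac2O, Et3N, DMAP, CH2Cl2) then gives 9.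

Step 2. What may go wrong: acid-promoted opening or rearrangement of the very electron-rich oxirane during reaction, work-up or chromatography. Fallback, from 2 back to the route at 10: dihydroxylation (OsO4 cat., NMO) gives rac-(1R,2R)-1,2-bis(4-benzyloxy-3-methoxyphenyl)ethane-1,2-diol F8, and Mitsunobu cyclodehydration (PPh3, DIAD) under neutral conditions gives cis-2,3-bis(4-benzyloxy-3-methoxyphenyl)oxirane F9. In step 5 this opens to the same ylide 10, so any loss of stereochemical fidelity in the closure is harmless.

Step 8. What may go wrong: over-reduction, that is hydrogenolysis of a benzylic ring C–O bond once the phenols are free. Fallback, from 15 back to 16: electron-transfer cleavage of the aryl benzyl ethers with lithium naphthalenide (LiC10H8) in THF at low temperature. The phenoxides formed make the rings too electron-rich to accept a further electron, which should protect the ring C–O bonds. No new compound is involved.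

## Further compounds

F1 | step 5 | (2R,5R)-2-tert-butyl-5-ethyl-1,3-dioxolan-4-one | CC[C@H]1O[C@@H](C(C)(C)C)OC1=O
F2 | step 5 | 5-bromo-2-tert-butyl-5-ethyl-1,3-dioxolan-4-one (acetal carbon as in F1, both C5 epimers) | CCC1(Br)O[C@@H](C(C)(C)C)OC1=O
F3 | step 5 | (2R,5Z)-2-tert-butyl-5-ethylidene-1,3-dioxolan-4-one | C/C=C1\O[C@@H](C(C)(C)C)OC1=O
F4 | step 5 | (2R,5S,6R,8R,9S)-2-tert-butyl-6,8-bis(4-benzyloxy-3-methoxyphenyl)-9-methyl-1,3,7-trioxaspiro[4.4]nonan-4-one | COc1cc([C@H]2O[C@@H](c3ccc(OCc4ccccc4)c(OC)c3)[C@H](C)[C@]26O[C@@H](C(C)(C)C)OC6=O)ccc1OCc1ccccc1
F5 | step 6 | (2R,3S,4S,5R)-2,5-bis(4-benzyloxy-3-methoxyphenyl)-3-hydroxy-4-methyloxolane-3-carboxylic acid | COc1cc([C@H]2O[C@@H](c3ccc(OCc4ccccc4)c(OC)c3)[C@H](C)[C@]2(C(=O)O)O)ccc1OCc1ccccc1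
F6 | step 3 | 2-oxobutanoyl chloride | CCC(=O)C(Cl)=O
F7 | step 3 | 4-benzyl-3-(2-oxobutanoyl)oxazolidin-2-one | CCC(=O)C(=O)N1C(Cc2ccccc2)COC1=O
F8 | step 2 | rac-(1R,2R)-1,2-bis(4-benzyloxy-3-methoxyphenyl)ethane-1,2-diol (one enantiomer drawn) | COc1cc([C@@H](O)[C@H](O)c2ccc(OCc3ccccc3)c(OC)c2)ccc1OCc1ccccc1
F9 | step 2 | cis-2,3-bis(4-benzyloxy-3-methoxyphenyl)oxirane (meso) | COc1cc([C@@H]2O[C@@H]2c3ccc(OCc4ccccc4)c(OC)c3)ccc1OCc1ccccc1
F0 | step 8 | none | none
A1 | alternative 1 | methyl 2,5-bis(4-benzyloxy-3-methoxyphenyl)-3-hydroxy-3,4-dimethyloxolane-2-carboxylate (ester in place of the C2 hydrogen of the target) | COc1cc([C@@]2(C(=O)OC)O[C@@H](c3ccc(OCc4ccccc4)c(OC)c3)[C@H](C)[C@]2(C)O)ccc1OCc1ccccc1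
A2 | alternative 1 | (3S,4R)-4-(4-benzyloxy-3-methoxyphenyl)-4-hydroxy-3-methylbutan-2-one | O[C@@H](c1ccc(OCc2ccccc2)c(OC)c1)[C@H](C)C(C)=O
A3 | alternative 1 | methyl 2-(4-benzyloxy-3-methoxyphenyl)-2-diazoacetate | COC(=O)C(=[N+]=[N-])c1ccc(OCc2ccccc2)c(OC)c1
A4 | alternative 2 | (2R,3S,4S,5R)-2-(4-benzyloxy-3-methoxyphenyl)-5-(4-hydroxy-3-methoxyphenyl)-3,4-dimethyloxolan-3-ol | COc1cc([C@H]2O[C@@H](c3ccc(O)c(OC)c3)[C@H](C)[C@]2(C)O)ccc1OCc1ccccc1
A5 | alternative 2 | (1R,2S,3S)-1-(4-benzyloxy-3-methoxyphenyl)-4-(4-hydroxy-3-methoxyphenyl)-2,3-dimethylbutane-1,2-diol | COc1cc([C@@H](O)[C@@](C)(O)[C@@H](C)Cc2ccc(O)c(OC)c2)ccc1OCc1ccccc1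
A6 | alternative 3 | 2,5-bis(4-benzyloxy-3-methoxyphenyl)-3,4-dimethyl-3-(dimethylphenylsilyl)oxolane (silicon in place of the C3 hydroxyl of the target) | COc1cc([C@H]2O[C@@H](c3ccc(OCc4ccccc4)c(OC)c3)[C@H](C)[C@]2(C)[Si](C)(C)c5ccccc5)ccc1OCc1ccccc1
A7 | alternative 3 | (R,Z)-[1-(4-benzyloxy-3-methoxyphenyl)-2-methylbut-2-en-1-yl]dimethyl(phenyl)silane | C/C=C(/C)[C@H](c1ccc(OCc2ccccc2)c(OC)c1)[Si](C)(C)c1ccccc1
A8 | alternative 3 | 4-benzyloxy-3-methoxybenzaldehyde | COc1cc(C=O)ccc1OCc1ccccc1
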